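## Analysis of the target

The target 30 is a trans-fused hydroazulene. A cyclopentane (C3–C4–C5–C6–C7) shares the C3–C7 bond with a cycloheptene (C1–C2–C3–C7–C8–C9–C10) whose only alkene is C9=C10, with a methyl group on C10. It has five stereocentres: the quaternary C3 (angular methyl), the tertiary carbinol C6 (hydroxyl and isopropyl), the ring-fusion CH C7, and the allylic carbinol carbons C8 (4-hydroxybenzoate) and C1 (acetate). The angular methyl, the C6 hydroxyl and the C7–C8 bond lie on one face of the cyclopentane; the isopropyl group, the C7 hydrogen and the C3–C2 bond lie on the other. The ester oxygens at C8 and C1 are cis to each other across the seven-membered ring and trans to the angular methyl. The sensitive groups are the tertiary alcohol, the two different allylic esters and the free phenol. The alcohol is beta to C8, so retro-aldol cleavage or loss of water threatens whenever C8 is a carbonyl. The difficulty lies in the congested C3–C7–C6 triad and in telling two similar allylic oxygens apart. The plan rests on one feature: C3 carries two two-carbon arms, C2–C1 and C7–C8. If the C6–C7 bond is cut and C6 is written as a ketone, both arms become CH2CHO groups, and C3 becomes the prochiral centre of an achiral keto dialdehyde.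

## Retrosynthetic reasoning

**Phenol and acetate (30 ⇒ 29 ⇒ 28).** The phenol is unmasked last from its silyl ether 29. The C1 acetate is traced to the alcohol 28. No selectivity between the two allylic oxygens is needed, because C8 is already esterified when the C1 hydroxyl first appears.

**Seven-membered ring (28 ⇒ 27).** The ring is cut at C1–C10, between the alkene carbon and the carbinol carbon. This is preferred to C8–C9 because the closure then meets an unhindered CH2CHO group rather than the crowded C8. A chromium/nickel-mediated (Nozaki–Hiyama–Kishi) addition of the Z iodoalkene to the aldehyde in 27 forms the ring, the C1 oxygen and the C1 stereocentre together and keeps the alkene geometry.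

**C8 ester and C1 aldehyde (27 ⇒ 26 ⇒ 21 + 24; 24 ⇒ 22).** The aldehyde is released from the dimethyl acetal 26. The aroyl group is attached to the C8 hydroxyl of 21 with the silyl-protected acid 24, made from 22.

**Iodoalkene (21 ⇒ 19).** The Z iodoalkene comes from the alkyne of 19 by hydroxyl-directed trans-hydroalumination and iodination. The C8 alkoxide fixes both the regiochemistry (iodine on C10) and the geometry (iodine cis to C8). A separately prepared silylated propenyl reagent would need extra steps to reach the same geometry.

**C8–C9 bond and C8 configuration (19 ⇒ 18 ⇒ 17 ⇒ 15 + 16).** The three carbons C9, C10 and the C10 methyl arrive as the alkynyl Grignard reagent 16, added to the C8 aldehyde of 15. The addition need not be selective: oxidation to the ynone 18 and a catalyst-controlled transfer hydrogenation set C8. Catalyst control is preferred to internal hydride delivery from the C6 hydroxyl. That carbinol is tertiary and part of the ring, so two chair transition states of opposite sense are both plausible.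

**Aldehyde differentiation (15 ⇒ 14).** Only the C1 formyl group of 14 is acetalised; the steric difference between the two formyl groups is used.

**Cyclopentane (14 ⇒ 13), the key disconnection.** Cutting C6–C7 gives the achiral keto dialdehyde 13. In the forward direction the chiral amino acid catalyst of step 7 forms an enamine on one arm, and this enamine attacks the ketone. One bond, one ring and the stereocentres C3, C6 and C7 result.

**Dialdehyde (13 ⇒ 11).** The two identical arms come from ozonolysis of a symmetric cyclopentene, which guarantees that they are equivalent.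

**Side chain (11 ⇒ 9 ⇒ 6 + 7).** The ketone chain is made by crossed aldol condensation of the non-enolisable aldehyde 6 with the methyl ketone 7, followed by conjugate reduction of the enone 9. The isopropyl group therefore comes in with a cheap ketone.

**Quaternary carbon (6 ⇒ 5 ⇒ 4 ⇒ 1 + 2).** The future C3 is made by methylation of the ester 1 with 2. The ester carbon is then adjusted to the aldehyde.

## Alternatives that were turned down

**Alternative 1: (4+3) annulation of a vinylcarbenoid.** The seven-membered ring is cut at C9–C10 and C2–C3, which leads back to the cyclopentenyl silyloxydiene A2 and the silyloxyvinyl diazo ester A3.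
- Forward key step: a chiral dirhodium tetracarboxylate converts A3 into a vinylcarbenoid, which cyclopropanates the terminal enol ether alkene of A2. Cope rearrangement of the cis-divinylcyclopropane then gives the hydroazulene A1.
- For it: the reaction class is established and convergent. It closes the seven-membered ring and sets the quaternary C3 under catalyst control in one operation. On precedent and on ring construction it is stronger than the chosen key step.
- Against it: A1 has the right ring but the wrong functionality.
  - The ester on C10 must be reduced to a methyl group.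
  - C1 and C8 emerge as masked ketones, and each needs a face-selective reduction.
  - The C9=C10 alkene must be rebuilt from a beta-keto ester.
  - C7 is still sp2, so the trans ring fusion must be set later.
  - The isopropyl group must be added to a hindered, enolisable C6 ketone from the correct face.
  - The Cope step must form a bond to a fully substituted diene terminus.
- Comparison: the chosen route carries the methyl and isopropyl groups and the correct oxidation levels from simple achiral materials, and it makes the tertiary carbinol in the ring-forming step. Fewer corrective steps follow its key step; the price is a key step without direct precedent.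

**Alternative 2: endoperoxide route.** Both C–O bonds at C8 and C1 are cut, which leads back to the ring diene A5 (C8=C9–C10=C1).
- Forward key step: dye-sensitised photooxygenation adds O2 across C8 and C1 of A5 in a (4+2) sense to give the endoperoxide A4. Reduction of the O–O bond would give the cis-1,4-diol with C9=C10 in place.
- For it: two stereocentres and the alkene position are fixed in one step. The cis relation of the oxygens follows from the mechanism, and attack anti to the angular methyl predicts the correct face. On the oxygenation pattern it is more direct than the chosen route, which sets C8 and C1 in two operations.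
- Against it: it is only an endgame. A5, with C3, C6 and C7 already set, must be made first, and the idea does not help there. The ene reaction at the allylic hydrogens competes with cycloaddition. The two secondary allylic alcohols formed must be told apart by steric difference alone.
- Comparison: the chosen route builds the skeleton and C3, C6 and C7 in its key step. It differentiates the two oxygens by the order in which they appear.

**Alternative 3: conjugate addition and aldol on a cyclopentenone.** C2–C3 and C7–C8 are cut, which leads back to the enone A7, the alkenylalane A9 and the iodoenal A8.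
- Forward key step: a chiral copper catalyst transfers the 1-silylvinyl group of A9 to C3 of A7. The aluminium enolate is trapped by A8 to give the anti aldol adduct A6; no ring is closed.
- For it: catalytic asymmetric conjugate addition to beta-methyl enones is a known way to a quaternary centre. Three components, including the complete C8–C10 iodoalkene, are joined in one flask. On precedent for the quaternary centre it is stronger than the chosen route.
- Against it: five-membered enones are the least selective substrates of this reaction. The aldol must be selective at two centres next to the new quaternary carbon. The tertiary carbinol C6 is left to an isopropyl nucleophile adding to a hindered, enolisable beta-hydroxy cyclopentanone, where enolisation, reduction and retro-aldol cleavage compete and the face is not clearly controlled. The silylvinyl group must also be converted into the CH2–CHO arm before ring closure.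
- Comparison: the chosen route has the isopropyl group in the ketone from the start, so C6 is made by ring-forming C–C bond formation. C8 is set by a catalyst-controlled reduction, not by an aldol next to a quaternary centre.

Key step: step 7

Remark on the chemistry: (R)-proline is chosen for step 7 because the hydrogen-bonded enamine model assigns the configuration of 14 to this enantiomer. If the sense of induction proves opposite, (S)-proline is used and nothing else changes.

Note: C1–C10 in the text are the skeleton labels of the analysis; locants inside names are systematic. The C8 centre is R in 19–27 and S in 28–30 with unchanged geometry, because the ranking of its neighbours changes on ring closure.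

## Route

Step 1
Reactants: 1 methyl cyclopent-3-ene-1-carboxylate; 2 iodomethane
Product: 4 methyl 1-methylcyclopent-3-ene-1-carboxylate, via lithium ester enolate 3 (not isolated)
Conditions: LiN(i-Pr)2, THF, −78 °C; then 2, −78 °C → rt
Reagents that add atoms: none
Why: Ester enolate alkylation: the enolate 3 is methylated by 2 in an SN2 reaction, which creates the future quaternary C3; the ring is symmetric, so no stereocentre arises.

Step 2
Reactants: 4 methyl 1-methylcyclopent-3-ene-1-carboxylate
Product: 5 (1-methylcyclopent-3-en-1-yl)methanol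
Conditions: LiAlH4, Et2O, 0 °C → rt
Reagents that add atoms: none
Why: Hydride reduction of an ester to the primary alcohol; the isolated alkene is inert to LiAlH4.

Step 3
Reactants: 5 (1-methylcyclopent-3-en-1-yl)methanol
Product: 6 1-methylcyclopent-3-ene-1-carbaldehyde
Conditions: TEMPO (10 mol %), PhI(OAc)2, CH2Cl2, rt
Reagents that add atoms: none
Why: Oxoammonium (TEMPO) oxidation stops at the aldehyde and leaves the alkene alone; 6 has no alpha-hydrogen and is carried on in solution because it is volatile.

Step 4
Reactants: 6 1-methylcyclopent-3-ene-1-carbaldehyde; 7 3-methylbutan-2-one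
Product: 9 (1E)-4-methyl-1-(1-methylcyclopent-3-en-1-yl)pent-1-en-3-one, via aldol adduct 8 (not isolated)
Conditions: NaOH (aq.), EtOH, excess 7, 0 → 50 °C
Reagents that add atoms: none
Why: Crossed aldol condensation of the Claisen–Schmidt type: 6 cannot enolise, and only the adduct 8 formed at the methyl group of 7 can lose water, so the E enone 9 should be the only condensation product; an adduct at the isopropyl carbon reverts.

Step 5
Reactants: 9 (1E)-4-methyl-1-(1-methylcyclopent-3-en-1-yl)pent-1-en-3-one
Product: 11 4-methyl-1-(1-methylcyclopent-3-en-1-yl)pentan-3-one, via silyl enol ether 10 (not isolated)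
Conditions: [(Ph3P)CuH]6 (cat.), PhMe2SiH, toluene, rt; then 1 M HCl, THF
Reagents that add atoms: dimethylphenylsilane, C[SiH](C)c1ccccc1 (its silicon stays only in 10)
Why: Copper hydride conjugate reduction (1,4-hydrosilylation): the monovalent copper hydride adds only to the electron-poor enone alkene and leaves the ring alkene untouched; acid hydrolysis of 10 gives the ketone.

Step 6
Reactants: 11 4-methyl-1-(1-methylcyclopent-3-en-1-yl)pentan-3-one
Product: 13 3-methyl-3-(4-methyl-3-oxopentyl)pentanedial, via ozonide 12 (not isolated)
Conditions: O3, CH2Cl2, −78 °C; then PPh3, −78 °C → rt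
Reagents that add atoms: ozone, [O-][O+]=O
Why: Ozonolysis with reductive work-up cleaves the only alkene; the two formyl arms are constitutionally identical, so 13 is achiral; it is used at once.

Step 7
Reactants: 13 3-methyl-3-(4-methyl-3-oxopentyl)pentanedial
Product: 14 (1R,2R,5R)-2-hydroxy-5-methyl-5-(2-oxoethyl)-2-(propan-2-yl)cyclopentane-1-carbaldehyde
Conditions: (R)-proline (20 mol %), DMF (0.05 M), 4 °C → rt
Reagents that add atoms: none
Why: Proposed new method: the amine of (R)-proline condenses with one formyl arm of 13 to give an E enamine, whose carbon C7 adds to the isopropyl ketone C6 while the carboxylic acid hydrogen-bonds to the ketone oxygen; hydrolysis of the iminium ion returns the catalyst and gives 14. The closest known reaction types are the proline-catalysed 5-enolexo aldolisation of formyl ketones to cis-2-hydroxycycloalkanecarbaldehydes and the proline-catalysed desymmetrising enolexo aldolisation of prochiral dialdehydes; their combination at a quaternary prochiral carbon with a branched ketone acceptor has not been shown. The cyclopentane closes in the 5-(enolexo)-exo-trig mode; a closure between the two formyl arms would need a cyclobutane and enamine formation at the hindered ketone is slow, so no other ring can form. C6 is set by the hydrogen bond, which holds the ketone oxygen on the side of the enamine nitrogen and so places the hydroxyl cis to the formyl group and the isopropyl group trans to it. C7 is set by the enamine face that the catalyst exposes and is also the thermodynamically preferred epimer, since the formyl group then lies trans to both the isopropyl group and the remaining CH2CHO arm. C3 is set by the choice between the two enantiotopic arms: in the cyclic transition state one substituent of C3 must lie in the enamine plane next to the C8 hydrogen, and allylic 1,3-strain should put the methyl group there and not the CH2CHO arm, which leaves the methyl group cis to C8. The step therefore needs facial control by the catalyst for the absolute configuration and arm selection through this strain element for the relative configuration at C3; the two unbranched arms form the enamine equally easily, so nothing else biases the choice.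

Step 8
Reactants: 14 (1R,2R,5R)-2-hydroxy-5-methyl-5-(2-oxoethyl)-2-(propan-2-yl)cyclopentane-1-carbaldehyde
Product: 15 (1R,2R,5R)-5-(2,2-dimethoxyethyl)-2-hydroxy-5-methyl-2-(propan-2-yl)cyclopentane-1-carbaldehyde
Conditions: MeOH, HC(OMe)3, PPTS (5 mol %), 0 °C
Reagents that add atoms: methanol, CO
Why: Kinetically selective acetalisation: the C1 formyl group sits on a CH2 group, whereas the C8 formyl group is attached to a ring carbon flanked by two fully substituted carbons and is hydrogen-bonded to the hydroxyl, so only C1 should react under cold, weakly acidic conditions; any equilibration at C7 favours the epimer already present.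

Step 9
Reactants: 15 (1R,2R,5R)-5-(2,2-dimethoxyethyl)-2-hydroxy-5-methyl-2-(propan-2-yl)cyclopentane-1-carbaldehyde; 16 prop-1-ynylmagnesium bromide
Product: 17 1-[(1S,2R,5R)-5-(2,2-dimethoxyethyl)-2-hydroxy-5-methyl-2-(propan-2-yl)cyclopentyl]but-2-yn-1-ol (both epimers at the new carbinol carbon C8)
Conditions: 16 (3 equiv), THF, −78 → 0 °C; NH4Cl (aq.)
Reagents that add atoms: none
Why: Addition of an alkynyl Grignard reagent to an aldehyde; one equivalent is consumed by the hydroxyl, the reagent is a weak base so enolisation should be limited, and the C8 configuration does not matter because both epimers are oxidised in step 10.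

Step 10
Reactants: 17 1-[(1S,2R,5R)-5-(2,2-dimethoxyethyl)-2-hydroxy-5-methyl-2-(propan-2-yl)cyclopentyl]but-2-yn-1-ol
Product: 18 1-[(1R,2R,5R)-5-(2,2-dimethoxyethyl)-2-hydroxy-5-methyl-2-(propan-2-yl)cyclopentyl]but-2-yn-1-one
Conditions: Dess–Martin periodinane, pyridine, CH2Cl2, 0 °C → rt
Reagents that add atoms: none
Why: Dess–Martin oxidation of a propargylic alcohol to the ynone; the tertiary hydroxyl and the acetal are inert, and the buffered medium avoids conjugate addition of the hydroxyl to the ynone.

Step 11
Reactants: 18 1-[(1R,2R,5R)-5-(2,2-dimethoxyethyl)-2-hydroxy-5-methyl-2-(propan-2-yl)cyclopentyl]but-2-yn-1-one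
Product: 19 (1R)-1-[(1S,2R,5R)-5-(2,2-dimethoxyethyl)-2-hydroxy-5-methyl-2-(propan-2-yl)cyclopentyl]but-2-yn-1-ol
Conditions: Ru[(R,R)-TsDPEN](p-cymene) (5 mol %), i-PrOH, rt
Reagents that add atoms: none
Why: Asymmetric transfer hydrogenation of an alkynyl ketone (Noyori type; TsDPEN is N-tosyl-1,2-diphenylethane-1,2-diamine): the divalent ruthenium hydride and the ligand NH deliver hydride and proton to one carbonyl face, distinguishing the alkynyl from the alkyl substituent, and this catalyst class normally overrides neighbouring stereocentres. By the usual sense for alkynyl alkyl ketones the (R,R)-catalyst should give the (R)-propargylic alcohol, which is the C8 geometry of the target; the medium is neutral, so the beta-hydroxy ynone should neither cyclise nor cleave.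

Step 12
Reactants: 19 (1R)-1-[(1S,2R,5R)-5-(2,2-dimethoxyethyl)-2-hydroxy-5-methyl-2-(propan-2-yl)cyclopentyl]but-2-yn-1-ol
Product: 21 (1R,2Z)-1-[(1S,2R,5R)-5-(2,2-dimethoxyethyl)-2-hydroxy-5-methyl-2-(propan-2-yl)cyclopentyl]-3-iodobut-2-en-1-ol, via alkenylalanate 20 (not isolated)
Conditions: NaAlH2(OCH2CH2OMe)2, THF, 0 °C → rt; then I2, THF, −78 → 0 °C
Reagents that add atoms: iodine, II; sodium bis(2-methoxyethoxy)aluminium dihydride, [Na+].[H][Al-]([H])(OCCOC)OCCOC (its aluminium and alkoxy groups stay only in 20)
Why: trans-Hydroalumination of a propargylic alcohol followed by iodinolysis: the C8 alkoxide directs hydride to C9 and aluminium to C10, giving the five-membered alanate 20 with aluminium cis to C8, and iodine replaces aluminium with retention, so only the Z iodoalkene should form; C8 is untouched.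

Step 13
Reactants: 22 4-hydroxybenzoic acid
Product: 24 4-[(tert-butyldimethylsilyl)oxy]benzoic acid, via bis-silyl derivative 23 (not isolated)
Conditions: t-BuMe2SiCl (2.2 equiv), imidazole, DMF, rt; then AcOH/THF/H2O, rt
Reagents that add atoms: tert-butyldimethylsilyl chloride, CC(C)(C)[Si](C)(C)Cl
Why: Silylation of both acidic groups, then selective hydrolysis of the labile silyl ester of 23; the aryl silyl ether stays and masks the phenol during esterification and the later acetylation.

Step 14
Reactants: 21 (1R,2Z)-1-[(1S,2R,5R)-5-(2,2-dimethoxyethyl)-2-hydroxy-5-methyl-2-(propan-2-yl)cyclopentyl]-3-iodobut-2-en-1-ol; 24 4-[(tert-butyldimethylsilyl)oxy]benzoic acid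
Product: 26 (1R,2Z)-1-[(1S,2R,5R)-5-(2,2-dimethoxyethyl)-2-hydroxy-5-methyl-2-(propan-2-yl)cyclopentyl]-3-iodobut-2-en-1-yl 4-[(tert-butyldimethylsilyl)oxy]benzoate, via mixed anhydride 25 (not isolated)
Conditions: 24, 2,4,6-trichlorobenzoyl chloride, Et3N, THF, rt; then 21, DMAP, toluene, 60 °C
Reagents that add atoms: 2,4,6-trichlorobenzoyl chloride, O=C(Cl)c1c(Cl)cc(Cl)cc1Cl (its atoms stay only in 25)
Why: Yamaguchi esterification: DMAP attacks the less hindered carbonyl of 25 and the acylpyridinium ion esterifies the secondary allylic alcohol with retention at C8; the tertiary C6 hydroxyl is too hindered to react.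

Step 15
Reactants: 26 (1R,2Z)-1-[(1S,2R,5R)-5-(2,2-dimethoxyethyl)-2-hydroxy-5-methyl-2-(propan-2-yl)cyclopentyl]-3-iodobut-2-en-1-yl 4-[(tert-butyldimethylsilyl)oxy]benzoate
Product: 27 (1R,2Z)-1-[(1S,2R,5R)-2-hydroxy-5-methyl-5-(2-oxoethyl)-2-(propan-2-yl)cyclopentyl]-3-iodobut-2-en-1-yl 4-[(tert-butyldimethylsilyl)oxy]benzoate
Conditions: PPTS (cat.), acetone/H2O, 45 °C
Reagents that add atoms: water, O
Why: Mild acid hydrolysis of a dimethyl acetal; the aryl silyl ether, the allylic ester, the iodoalkene and the tertiary alcohol should tolerate pyridinium tosylate in wet acetone.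

Step 16
Reactants: 27 (1R,2Z)-1-[(1S,2R,5R)-2-hydroxy-5-methyl-5-(2-oxoethyl)-2-(propan-2-yl)cyclopentyl]-3-iodobut-2-en-1-yl 4-[(tert-butyldimethylsilyl)oxy]benzoate
Product: 28 (3R,3aS,4S,7S,8aR)-3,7-dihydroxy-6,8a-dimethyl-3-(propan-2-yl)-1,2,3,3a,4,7,8,8a-octahydroazulen-4-yl 4-[(tert-butyldimethylsilyl)oxy]benzoate
Conditions: CrCl2 (6 equiv), NiCl2 (2 mol %), DMSO (0.005 M), rt
Reagents that add atoms: none
Why: Intramolecular Nozaki–Hiyama–Kishi reaction: zerovalent nickel inserts into the C–I bond, the alkenyl group passes to trivalent chromium with retention of geometry and adds only to the aldehyde, closing the seven-membered ring (7-exo-trig at the carbonyl); esters and free hydroxyl groups are tolerated. C1 is set here: allylic 1,2-strain with the C10 methyl keeps the new C–O bond out of the alkene plane, and the position syn to the angular methyl at C3 is the more crowded, which should favour the alcohol trans to that methyl as in the target.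

Step 17
Reactants: 28 (3R,3aS,4S,7S,8aR)-3,7-dihydroxy-6,8a-dimethyl-3-(propan-2-yl)-1,2,3,3a,4,7,8,8a-octahydroazulen-4-yl 4-[(tert-butyldimethylsilyl)oxy]benzoate
Product: 29 (3R,3aS,4S,7S,8aR)-7-(acetyloxy)-3-hydroxy-6,8a-dimethyl-3-(propan-2-yl)-1,2,3,3a,4,7,8,8a-octahydroazulen-4-yl 4-[(tert-butyldimethylsilyl)oxy]benzoate
Conditions: Ac2O, pyridine, DMAP (cat.), CH2Cl2, 0 °C
Reagents that add atoms: acetic anhydride, CC(=O)OC(C)=O
Why: DMAP-catalysed acetylation of the secondary allylic alcohol; the tertiary C6 hydroxyl, flanked by the isopropyl group and the ring fusion, should not react at 0 °C.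

Step 18
Reactants: 29 (3R,3aS,4S,7S,8aR)-7-(acetyloxy)-3-hydroxy-6,8a-dimethyl-3-(propan-2-yl)-1,2,3,3a,4,7,8,8a-octahydroazulen-4-yl 4-[(tert-butyldimethylsilyl)oxy]benzoate
Product: 30 (3R,3aS,4S,7S,8aR)-7-(acetyloxy)-3-hydroxy-6,8a-dimethyl-3-(propan-2-yl)-1,2,3,3a,4,7,8,8a-octahydroazulen-4-yl 4-hydroxybenzoate
Conditions: Bu4NF, AcOH, THF, 0 °C
Reagents that add atoms: none
Why: Fluoride cleavage of an aryl silyl ether; acetic acid buffers the phenoxide so that neither ester should migrate or hydrolyse.

## Compound list

1 | methyl cyclopent-3-ene-1-carboxylate | COC(=O)C1CC=CC1 | starting material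
2 | iodomethane | CI | starting material
3 | lithium enolate of 1 | COC(O[Li])=C1CC=CC1 | intermediate (not isolated)
4 | methyl 1-methylcyclopent-3-ene-1-carboxylate | COC(=O)C1(C)CC=CC1 | intermediate
5 | (1-methylcyclopent-3-en-1-yl)methanol | OCC1(C)CC=CC1 | intermediate
6 | 1-methylcyclopent-3-ene-1-carbaldehyde | O=CC1(C)CC=CC1 | intermediate
7 | 3-methylbutan-2-one | CC(C)C(C)=O | starting material
8 | 1-hydroxy-4-methyl-1-(1-methylcyclopent-3-en-1-yl)pentan-3-one (racemic) | CC(C)C(=O)CC(O)C1(C)CC=CC1 | intermediate (not isolated)
9 | (1E)-4-methyl-1-(1-methylcyclopent-3-en-1-yl)pent-1-en-3-one | CC(C)C(=O)/C=C/C1(C)CC=CC1 | intermediate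
10 | dimethyl{[4-methyl-1-(1-methylcyclopent-3-en-1-yl)pent-2-en-3-yl]oxy}(phenyl)silane (enol ether geometry not defined) | CC(C)C(O[Si](C)(C)c1ccccc1)=CCC1(C)CC=CC1 | intermediate (not isolated)
11 | 4-methyl-1-(1-methylcyclopent-3-en-1-yl)pentan-3-one | CC(C)C(=O)CCC1(C)CC=CC1 | intermediate
12 | 3-methyl-3-(4-methyl-3-oxopentyl)-6,7,8-trioxabicyclo[3.2.1]octane | CC(C)C(=O)CCC1(C)CC2OOC(C1)O2 | intermediate (not isolated)
13 | 3-methyl-3-(4-methyl-3-oxopentyl)pentanedial | O=CCC(C)(CC=O)CCC(=O)C(C)C | intermediate
14 | (1R,2R,5R)-2-hydroxy-5-methyl-5-(2-oxoethyl)-2-(propan-2-yl)cyclopentane-1-carbaldehyde | O=CC[C@@]1(C)CC[C@@](O)(C(C)C)[C@@H]1C=O | intermediate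
15 | (1R,2R,5R)-5-(2,2-dimethoxyethyl)-2-hydroxy-5-methyl-2-(propan-2-yl)cyclopentane-1-carbaldehyde | COC(OC)C[C@@]1(C)CC[C@@](O)(C(C)C)[C@@H]1C=O | intermediate
16 | prop-1-ynylmagnesium bromide | CC#C[Mg]Br | starting material
17 | 1-[(1S,2R,5R)-5-(2,2-dimethoxyethyl)-2-hydroxy-5-methyl-2-(propan-2-yl)cyclopentyl]but-2-yn-1-ol (both carbinol epimers) | COC(OC)C[C@@]1(C)CC[C@@](O)(C(C)C)[C@@H]1C(O)C#CC | intermediate
18 | 1-[(1R,2R,5R)-5-(2,2-dimethoxyethyl)-2-hydroxy-5-methyl-2-(propan-2-yl)cyclopentyl]but-2-yn-1-one | COC(OC)C[C@@]1(C)CC[C@@](O)(C(C)C)[C@@H]1C(=O)C#CC | intermediate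
19 | (1R)-1-[(1S,2R,5R)-5-(2,2-dimethoxyethyl)-2-hydroxy-5-methyl-2-(propan-2-yl)cyclopentyl]but-2-yn-1-ol | COC(OC)C[C@@]1(C)CC[C@@](O)(C(C)C)[C@@H]1[C@@H](O)C#CC | intermediate
20 | disodium alkenylalanate of 19: five-membered 1,2-oxaaluminole ring (Al bound to the C8 oxygen and to C10, two 2-methoxyethoxy ligands), tertiary alkoxide bound to a second hydridoaluminate | COC(OC)C[C@@]1(C)CC[C@@](O[Al-]([H])(OCCOC)OCCOC)(C(C)C)[C@@H]1[C@H]2O[Al-](OCCOC)(OCCOC)C(C)=C2.[Na+].[Na+] | intermediate (not isolated)
21 | (1R,2Z)-1-[(1S,2R,5R)-5-(2,2-dimethoxyethyl)-2-hydroxy-5-methyl-2-(propan-2-yl)cyclopentyl]-3-iodobut-2-en-1-ol | COC(OC)C[C@@]1(C)CC[C@@](O)(C(C)C)[C@@H]1[C@@H](O)/C=C(/C)I | intermediate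
22 | 4-hydroxybenzoic acid | OC(=O)c1ccc(O)cc1 | starting material
23 | tert-butyldimethylsilyl 4-[(tert-butyldimethylsilyl)oxy]benzoate | CC(C)(C)[Si](C)(C)OC(=O)c1ccc(O[Si](C)(C)C(C)(C)C)cc1 | intermediate (not isolated)
24 | 4-[(tert-butyldimethylsilyl)oxy]benzoic acid | OC(=O)c1ccc(O[Si](C)(C)C(C)(C)C)cc1 | intermediate
25 | 4-[(tert-butyldimethylsilyl)oxy]benzoic 2,4,6-trichlorobenzoic anhydride | CC(C)(C)[Si](C)(C)Oc1ccc(cc1)C(=O)OC(=O)c1c(Cl)cc(Cl)cc1Cl | intermediate (not isolated)
26 | (1R,2Z)-1-[(1S,2R,5R)-5-(2,2-dimethoxyethyl)-2-hydroxy-5-methyl-2-(propan-2-yl)cyclopentyl]-3-iodobut-2-en-1-yl 4-[(tert-butyldimethylsilyl)oxy]benzoate | COC(OC)C[C@@]1(C)CC[C@@](O)(C(C)C)[C@@H]1[C@@H](OC(=O)c1ccc(O[Si](C)(C)C(C)(C)C)cc1)/C=C(/C)I | intermediate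
27 | (1R,2Z)-1-[(1S,2R,5R)-2-hydroxy-5-methyl-5-(2-oxoethyl)-2-(propan-2-yl)cyclopentyl]-3-iodobut-2-en-1-yl 4-[(tert-butyldimethylsilyl)oxy]benzoate | O=CC[C@@]1(C)CC[C@@](O)(C(C)C)[C@@H]1[C@@H](OC(=O)c1ccc(O[Si](C)(C)C(C)(C)C)cc1)/C=C(/C)I | intermediate
28 | (3R,3aS,4S,7S,8aR)-3,7-dihydroxy-6,8a-dimethyl-3-(propan-2-yl)-1,2,3,3a,4,7,8,8a-octahydroazulen-4-yl 4-[(tert-butyldimethylsilyl)oxy]benzoate | O[C@H]1C[C@@]2(C)CC[C@@](O)(C(C)C)[C@@H]2[C@@H](OC(=O)c2ccc(O[Si](C)(C)C(C)(C)C)cc2)C=C1C | intermediate
29 | (3R,3aS,4S,7S,8aR)-7-(acetyloxy)-3-hydroxy-6,8a-dimethyl-3-(propan-2-yl)-1,2,3,3a,4,7,8,8a-octahydroazulen-4-yl 4-[(tert-butyldimethylsilyl)oxy]benzoate | CC(=O)O[C@H]1C[C@@]2(C)CC[C@@](O)(C(C)C)[C@@H]2[C@@H](OC(=O)c2ccc(O[Si](C)(C)C(C)(C)C)cc2)C=C1C | intermediate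
30 | (3R,3aS,4S,7S,8aR)-7-(acetyloxy)-3-hydroxy-6,8a-dimethyl-3-(propan-2-yl)-1,2,3,3a,4,7,8,8a-octahydroazulen-4-yl 4-hydroxybenzoate | CC(=O)O[C@H]1C[C@@]2(C)CC[C@@](O)(C(C)C)[C@@H]2[C@@H](OC(=O)c2ccc(O)cc2)C=C1C | target

## Step count and least certain steps

Total: 18 steps. Longest linear sequence: 17 steps (steps 1–12 and 14–18); step 13 is a one-step side branch.

**Step 7 (key step).**
- What may go wrong: ring closure onto the branched ketone may be slow, so intermolecular aldol reactions between formyl groups take over. Discrimination between the two arms may be incomplete, which erodes the configuration at C3 relative to C6 and C7. Water may be lost from the aldol under the amine catalyst.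
- Fallback (known chemistry): it sets out from 11 and returns at 19; the quaternary centre is made as a racemate and resolved by the catalyst-controlled reduction already in the route.
  - Ozonolysis of 11 in acidic methanol, followed by bicarbonate and dimethyl sulfide, differentiates the termini and gives racemic 3-(2,2-dimethoxyethyl)-3,7-dimethyl-6-oxooctanal F1.
  - Pyrrolidinium acetate closes the ring by the known amine-catalysed 5-enolexo aldolisation of a formyl ketone, under the same strain control. This gives the racemate of 15, racemic 5-(2,2-dimethoxyethyl)-2-hydroxy-5-methyl-2-(propan-2-yl)cyclopentane-1-carbaldehyde F2. The selective acetalisation of step 8 is no longer needed.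
  - Steps 9 and 10, unchanged, give the racemate of 17, racemic 1-[5-(2,2-dimethoxyethyl)-2-hydroxy-5-methyl-2-(propan-2-yl)cyclopentyl]but-2-yn-1-ol F3, and the racemate of 18, racemic 1-[5-(2,2-dimethoxyethyl)-2-hydroxy-5-methyl-2-(propan-2-yl)cyclopentyl]but-2-yn-1-one F4.
  - In step 11 the catalyst sets the same carbinol configuration in both enantiomers of F4. The racemate becomes two diastereomers: 19 and (1R)-1-[(1R,2S,5S)-5-(2,2-dimethoxyethyl)-2-hydroxy-5-methyl-2-(propan-2-yl)cyclopentyl]but-2-yn-1-ol F5. They are separated by chromatography and 19 continues. Half of the material is lost.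

**Step 9.**
- What may go wrong: the magnesium alkoxide of the beta-hydroxy aldehyde may undergo retro-aldol ring opening, or C7 may epimerise, before the hindered aldehyde is attacked.
- Fallback: it sets out from 15 and returns at 17; no alkoxide is allowed to form.
  - The tertiary hydroxyl is silylated with N-(trimethylsilyl)imidazole to give (1R,2R,5R)-5-(2,2-dimethoxyethyl)-5-methyl-2-(propan-2-yl)-2-[(trimethylsilyl)oxy]cyclopentane-1-carbaldehyde F6.
  - Addition of 16 gives 1-[(1S,2R,5R)-5-(2,2-dimethoxyethyl)-5-methyl-2-(propan-2-yl)-2-[(trimethylsilyl)oxy]cyclopentyl]but-2-yn-1-ol F7.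
  - K2CO3 in methanol removes the silyl group and gives 17.

**Step 11.**
- What may go wrong: the crowded surroundings of C8 may override catalyst control and give the other carbinol epimer. The beta-hydroxy ynone may cyclise by conjugate addition of the hydroxyl if the medium becomes basic.
- Fallback: it sets out from 18 and returns at 19. Control is changed from catalyst to substrate by internal hydride delivery (Evans–Saksena reduction, Me4NBH(OAc)3, MeCN/AcOH, −30 °C) from the boron-bound C6 oxygen under acidic conditions. With the slim alkynyl group on the ketone, the chair that keeps the isopropyl group and the acyl carbon pseudo-equatorial on the cyclopentane should deliver hydride to the face that gives 19. This fallback makes no compound outside the list (F0).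

**Step 16.**
- What may go wrong: facial selectivity at C1 may be poor or reversed, because the conformational argument for the seven-membered transition state is not strong. Reduction of the C–I bond without ring closure may also compete at high dilution.
- Fallback: it sets out from the crude product of step 16 (made from 27) and returns at 29. The C1 epimer, (3R,3aS,4S,7R,8aR)-3,7-dihydroxy-6,8a-dimethyl-3-(propan-2-yl)-1,2,3,3a,4,7,8,8a-octahydroazulen-4-yl 4-[(tert-butyldimethylsilyl)oxy]benzoate F8, is separated. It is converted into the acetate with inversion by a Mitsunobu reaction (acetic acid, PPh3, diisopropyl azodicarboxylate), which gives 29 directly. Any 28 formed alongside is acetylated as in step 17.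

## Further compounds

F1 | step 7 | racemic 3-(2,2-dimethoxyethyl)-3,7-dimethyl-6-oxooctanal | O=CCC(C)(CC(OC)OC)CCC(=O)C(C)C
F2 | step 7 | racemic 5-(2,2-dimethoxyethyl)-2-hydroxy-5-methyl-2-(propan-2-yl)cyclopentane-1-carbaldehyde, relative configuration (1R*,2R*,5R*), the racemate of 15 | COC(OC)C[C@@]1(C)CC[C@@](O)(C(C)C)[C@@H]1C=O.COC(OC)C[C@]1(C)CC[C@](O)(C(C)C)[C@H]1C=O
F3 | step 7 | racemic 1-[5-(2,2-dimethoxyethyl)-2-hydroxy-5-methyl-2-(propan-2-yl)cyclopentyl]but-2-yn-1-ol, ring configuration (1S*,2R*,5R*), both carbinol epimers, the racemate of 17 | COC(OC)C[C@@]1(C)CC[C@@](O)(C(C)C)[C@@H]1C(O)C#CC.COC(OC)C[C@]1(C)CC[C@](O)(C(C)C)[C@H]1C(O)C#CC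
F4 | step 7 | racemic 1-[5-(2,2-dimethoxyethyl)-2-hydroxy-5-methyl-2-(propan-2-yl)cyclopentyl]but-2-yn-1-one, relative configuration (1R*,2R*,5R*), the racemate of 18 | COC(OC)C[C@@]1(C)CC[C@@](O)(C(C)C)[C@@H]1C(=O)C#CC.COC(OC)C[C@]1(C)CC[C@](O)(C(C)C)[C@H]1C(=O)C#CC
F5 | step 7 | (1R)-1-[(1R,2S,5S)-5-(2,2-dimethoxyethyl)-2-hydroxy-5-methyl-2-(propan-2-yl)cyclopentyl]but-2-yn-1-ol | COC(OC)C[C@]1(C)CC[C@](O)(C(C)C)[C@H]1[C@@H](O)C#CC
F6 | step 9 | (1R,2R,5R)-5-(2,2-dimethoxyethyl)-5-methyl-2-(propan-2-yl)-2-[(trimethylsilyl)oxy]cyclopentane-1-carbaldehyde | COC(OC)C[C@@]1(C)CC[C@@](O[Si](C)(C)C)(C(C)C)[C@@H]1C=O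
F7 | step 9 | 1-[(1S,2R,5R)-5-(2,2-dimethoxyethyl)-5-methyl-2-(propan-2-yl)-2-[(trimethylsilyl)oxy]cyclopentyl]but-2-yn-1-ol (both carbinol epimers) | COC(OC)C[C@@]1(C)CC[C@@](O[Si](C)(C)C)(C(C)C)[C@@H]1C(O)C#CC
F0 | step 11 | none | none
F8 | step 16 | (3R,3aS,4S,7R,8aR)-3,7-dihydroxy-6,8a-dimethyl-3-(propan-2-yl)-1,2,3,3a,4,7,8,8a-octahydroazulen-4-yl 4-[(tert-butyldimethylsilyl)oxy]benzoate | O[C@@H]1C[C@@]2(C)CC[C@@](O)(C(C)C)[C@@H]2[C@@H](OC(=O)c2ccc(O[Si](C)(C)C(C)(C)C)cc2)C=C1C
A1 | alternative 1 | methyl (8a'R)-4',7'-bis[(tert-butyldimethylsilyl)oxy]-8a'-methyl-1',2',8',8a'-tetrahydro-5'H-spiro[1,3-dioxolane-2,3'-azulene]-6'-carboxylate (hydroazulene bis(silyl enol ether) ester with the C6 ketal) | COC(=O)C1=C(O[Si](C)(C)C(C)(C)C)C[C@@]2(C)CCC3(OCCO3)C2=C(O[Si](C)(C)C(C)(C)C)C1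
A2 | alternative 1 | tert-butyl{[1-(7-methyl-1,4-dioxaspiro[4.4]non-6-en-6-yl)ethenyl]oxy}dimethylsilane | C=C(O[Si](C)(C)C(C)(C)C)C1=C(C)CCC12OCCO2
A3 | alternative 1 | methyl 3-[(tert-butyldimethylsilyl)oxy]-2-diazobut-3-enoate | COC(=O)C(=[N+]=[N-])C(=C)O[Si](C)(C)C(C)(C)C
A4 | alternative 2 | endoperoxide of A5 across C8 and C1 (peroxide bridge cis to the C7 hydrogen, triethylsilyl ether at C6) | CC1=C[C@@H]2OO[C@H]1C[C@@]3(C)CC[C@@](O[Si](CC)(CC)CC)(C(C)C)[C@H]23
A5 | alternative 2 | triethyl{[(3R,3aR,8aR)-6,8a-dimethyl-3-(propan-2-yl)-1,2,3,3a,8,8a-hexahydroazulen-3-yl]oxy}silane | CC1=CC[C@@]2(C)CC[C@@](O[Si](CC)(CC)CC)(C(C)C)[C@@H]2C=C1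
A6 | alternative 3 | (2S,3S)-2-[(1R,2Z)-1-hydroxy-3-iodobut-2-en-1-yl]-3-methyl-3-[1-(trimethylsilyl)ethenyl]cyclopentan-1-one | O=C1CC[C@](C)(C(=C)[Si](C)(C)C)[C@H]1[C@@H](O)/C=C(/C)I
A7 | alternative 3 | 3-methylcyclopent-2-en-1-one | CC1=CC(=O)CC1
A8 | alternative 3 | (2Z)-3-iodobut-2-enal | C/C(I)=C/C=O
A9 | alternative 3 | bis(2-methylpropyl)[1-(trimethylsilyl)ethenyl]alumane | CC(C)C[Al](CC(C)C)C(=C)[Si](C)(C)C
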